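(All runs were generated by integration for an exercise, and the scatter is random.)

Open the minutes with the autumn run: it is this very flask, followed so far. The summer run has more partner.

| flask | starting material | partner | remark | time |
|---|---|---|---|---|
| autumn | 0.20 mM | 0.50 mM (fed, over 6.0 s) | the very flask that is asked about, followed so far; the fed solution adds 0.25 times the starting volume |  |
| summer | 0.20 mM | 0.75 mM (fed, over 6.0 s) | run made earlier; the fed solution adds 0.25 times the starting volume |  |
| flask | 0.20 mM | 0.500 mM (fed, over 6.0 s) | the fed solution adds 0.25 times the starting volume | 40 min |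

| run | time / min | intermediate B / % | target / % | starting material / % |
|---|---|---|---|---|
| autumn | 1.00 | 33.9 | 8.8 | 40.2 |
| autumn | 2.00 | 28.8 | 22.1 | 19.3 |
| autumn | 3.00 | 19.5 | 32.0 | 9.7 |
| autumn | 4.00 | 12.5 | 38.5 | 5.2 |
| autumn | 5.00 | 7.1 | 42.3 | 3.2 |
| autumn | 6.00 | 4.5 | 44.8 | 1.5 |
| autumn | 8.00 | 1.2 | 47.1 | 0.4 |
| summer | 0.833 | 39.4 | 7.8 | 31.6 |
| summer | 2.50 | 22.4 | 31.4 | 4.7 |
| summer | 5.00 | 5.8 | 43.6 | 0.8 |
| summer | 6.00 | 3.2 | 45.4 | 0.7 |
| summer | 10.0 | 0.6 | 48.1 | 0 |
| summer | 12.0 | 0.2 | 48.5 | 0 |
| summer | 15.0 | 0.3 | 48.9 | 0.2 |

(each reading ± 0.3 percentage points)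
- charges are per starting volume, the dose included; the dosed solution carries all of it
- the earlier runs were read with a standard deviation of 0.3 percentage points
- time, not beyond 40 min, at which the flask holds most intermediate B
- the amount of intermediate B, in percent of the starting material charged, at that time

The analyst reported on the autumn run. At 8.00 min, target held against starting material lost and no longer standing as intermediate B was 0.479. She called this the target share, a selectivity. The same ratio stood at 0.426 at 2.00 min of the autumn run, so hers is a late reading.

The kineticist read target's rate over intermediate B between 2.00 min and 3.00 min of the autumn run, and got 0.410 min⁻¹. Divided by the share, that gave intermediate B a whole loss constant of 0.856 min⁻¹.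

The analyst added that starting material fell at a mean 0.823 min⁻¹ over the first 2.00 min of the autumn run. In the summer run it fell at 1.22 min⁻¹. That is a factor 1.48 for a factor 1.50 in partner, so she took the mean constant as proportional to the partner charge.

The chair divided the two rates and got 0.960: the crossing ratio, starting material's fall constant over intermediate B's loss constant. Taking both steps as plain first-order, gain equals loss at the peak, so intermediate B over starting material equals this ratio. In the autumn run that reading ratio was 0.843 at 1.00 min and 1.49 at 2.00 min. The meeting therefore put this flask's peak at 1.23 min.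

For plain first-order steps, the height is the ratio raised to one over one minus itself, here 36.0%. The meeting committed to a height between the reading of 33.9% and that figure.

The forecast gave 1.15 min and 34.3%, taking the peak where “B's formation equals its loss”.

This flask holds most intermediate B at 1.18 min, with 34.1%.

    starting material + partner ⇌ intermediate A (K = 1300 L mol⁻¹, k = 56.1 L mol⁻¹ s⁻¹)
    intermediate A → intermediate B (k = 0.197 s⁻¹)
    intermediate B → target (k = 0.00689 s⁻¹)
    partner + intermediate A ⇌ intermediate C (K = 11700 L mol⁻¹, k = 71.7 L mol⁻¹ s⁻¹)
    intermediate B ⇌ intermediate D (K = 1.38, k = 0.00764 s⁻¹)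
    partner → decomposition product (k = 5.69 × 10⁻⁶ s⁻¹)
    intermediate D → decomposed reagent (k = 0.104 s⁻¹)

Starting material stands at 35.2% then, so intermediate B over starting material is 0.969, against the crossing ratio of 0.960. Now take the neighbour flask with 0.30 mM of partner. Scaled by charge, its crossing ratio is 0.576. The height rule gives 27.2%, and that neighbour flask peaked at 25.7%.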